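**Plan** (target numbering: O1, C2 bearing the trimethoxyphenyl group, C3 bearing CH2OH, C4 bearing the benzyl group, C5)

- Retrosynthesis: ring A (the tetrahydrofuran) is cut at C2–C3, then at the O1–C2 ether bond. Before that, the CH2OH carbon on C3 is raised to a carbonyl and tied through oxygen to the benzylic carbon on C4, giving a gamma-lactone (ring B) that is not in the target; ring B is cut last by an aldol C–C bond.
- Forward: ring B is made first by an auxiliary-controlled aldol/lactonisation, the (3,4,5-trimethoxyphenyl)methyl ether is attached, and ring A is closed by insertion of a rhodium carbenoid at C3 into the C2–H bond. Ring B is then opened with LiAlH4 and its benzylic oxygen removed by hydrogenolysis.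
- Enabling feature: C2–H is benzylic, alpha to O1 and 1,5 to C3; C3 is alpha to the carbonyl that becomes the CH2OH carbon, so it can carry a diazo group; rings A and B can only be cis-fused.
- Stereochemistry: C4 from the aldol (oxazolidinone control), C3 from the cis fusion of rings A and B in the key step, C2 by thermodynamic equilibration to the 2,3-trans arrangement in step 9.

Key step: step 7

Remark: the insertion is assumed to give mainly the epimer with the C2 aryl group cis to the lactone carbonyl; the route does not depend on this, because C2 is equilibrated afterwards.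

**Step 1**
Reactants: 1 (R)-4-benzyl-1,3-oxazolidin-2-one; 2 methyl 4-chloro-4-oxobutanoate
Product: 3 methyl 4-[(4R)-4-benzyl-2-oxo-1,3-oxazolidin-3-yl]-4-oxobutanoate
Conditions: n-BuLi, THF, −78 °C; then 2, −78 to 0 °C
Reagents that add atoms: none
Why: N-acylation of the lithiated oxazolidinone with an acid chloride is the standard entry to N-acyl oxazolidinones and leaves the methyl ester untouched at −78 °C; no stereocentre is formed.

**Step 2**
Reactants: 3 methyl 4-[(4R)-4-benzyl-2-oxo-1,3-oxazolidin-3-yl]-4-oxobutanoate; 4 4-(benzyloxy)-3-methoxybenzaldehyde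
Product: 6 (4R)-4-benzyl-3-{(2R,3R)-2-[4-(benzyloxy)-3-methoxyphenyl]-5-oxooxolane-3-carbonyl}-1,3-oxazolidin-2-one, via syn-aldol adduct 5 (not isolated)
Conditions: Bu2BOTf, i-Pr2NEt, CH2Cl2, −78 to 0 °C; 4, −78 °C to rt; H2O2, pH 7 buffer, MeOH, 0 °C; TsOH (cat.), CH2Cl2, rt
Reagents that add atoms: none
Why: Evans syn-aldol reaction: the (Z)-boron enolate formed alpha to the imide adds to the aldehyde through a chair transition state on the face away from the auxiliary benzyl group, which sets C4 of the target (and the benzylic carbinol centre), and the new hydroxyl then lactonises onto the methyl ester to give the trans gamma-lactone (ring B).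

**Step 3**
Reactants: 6 (4R)-4-benzyl-3-{(2R,3R)-2-[4-(benzyloxy)-3-methoxyphenyl]-5-oxooxolane-3-carbonyl}-1,3-oxazolidin-2-one
Product: 8 (2R,3R)-2-[4-(benzyloxy)-3-methoxyphenyl]-5-oxooxolane-3-carboxylic acid, via peroxy acid 7 (not isolated)
Conditions: LiOH, H2O2, THF/H2O, 0 °C; Na2SO3 (aq); HCl (aq) to pH 2
Reagents that add atoms: hydrogen peroxide, OO (acting as LiOOH)
Why: hydroperoxide attacks the exocyclic imide carbonyl selectively (standard oxazolidinone removal), sulfite reduces the peroxy acid, and acidification recloses any opened lactone to the stable trans acid, so both stereocentres are kept.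

**Step 4**
Reactants: 8 (2R,3R)-2-[4-(benzyloxy)-3-methoxyphenyl]-5-oxooxolane-3-carboxylic acid
Product: 9 (4S,5R)-5-[4-(benzyloxy)-3-methoxyphenyl]-4-(hydroxymethyl)oxolan-2-one
Conditions: BH3·SMe2, THF, 0 °C to rt; aqueous work-up
Reagents that add atoms: none
Why: borane reduces a carboxylic acid much faster than a lactone, and the neutral conditions avoid migration of the lactone to the new primary hydroxyl; no stereocentre is touched.

**Step 5**
Reactants: 9 (4S,5R)-5-[4-(benzyloxy)-3-methoxyphenyl]-4-(hydroxymethyl)oxolan-2-one; 10 5-(bromomethyl)-1,2,3-trimethoxybenzene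
Product: 11 (4S,5R)-5-[4-(benzyloxy)-3-methoxyphenyl]-4-{[(3,4,5-trimethoxyphenyl)methoxy]methyl}oxolan-2-one
Conditions: Ag2O, 4 Å molecular sieves, CH2Cl2, rt, dark
Reagents that add atoms: none
Why: silver-assisted Williamson etherification with the activated benzylic bromide proceeds without alkoxide formation, so the lactone can neither migrate nor epimerise.

**Step 6**
Reactants: 11 (4S,5R)-5-[4-(benzyloxy)-3-methoxyphenyl]-4-{[(3,4,5-trimethoxyphenyl)methoxy]methyl}oxolan-2-one
Product: 13 (4S,5R)-5-[4-(benzyloxy)-3-methoxyphenyl]-3-diazo-4-{[(3,4,5-trimethoxyphenyl)methoxy]methyl}oxolan-2-one, via trifluoroacetyl lactone 12 (not isolated)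
Conditions: LiN(SiMe3)2, THF, −78 °C, then CF3CO2CH2CF3; MsN3, Et3N, H2O (1 equiv), MeCN, rt
Reagents that add atoms: 2,2,2-trifluoroethyl trifluoroacetate, O=C(OCC(F)(F)F)C(F)(F)F (trifluoroacetyl group of 12); methanesulfonyl azide, CS(=O)(=O)N=[N+]=[N-]
Why: deacylative (Regitz-type) diazo transfer: the lactone enolate is trifluoroacetylated to activate C3, and the sulfonyl azide then transfers the diazo group with loss of the trifluoroacetyl group as its sulfonamide; C4 and the benzylic centre are not acidic and are kept.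

**Step 7**
Reactants: 13 (4S,5R)-5-[4-(benzyloxy)-3-methoxyphenyl]-3-diazo-4-{[(3,4,5-trimethoxyphenyl)methoxy]methyl}oxolan-2-one
Product: 14 (1R,2S,5S,6R)-6-[4-(benzyloxy)-3-methoxyphenyl]-2-(3,4,5-trimethoxyphenyl)-3,7-dioxabicyclo[3.3.0]octan-8-one
Conditions: Rh2(OAc)4 (2 mol%), CH2Cl2, rt, slow addition of 13
Reagents that add atoms: none
Why: Rh2(OAc)4 converts the diazo lactone into an electrophilic rhodium carbenoid at C3, which inserts through a concerted three-centre transition state into the C2–H bond that is benzylic, alpha to O1 and 1,5 to C3. The closest known reaction type is the intramolecular rhodium-carbenoid C–H insertion of alpha-diazo gamma-lactones bearing a benzyloxymethyl group, which gives 2-aryl-3,7-dioxabicyclo[3.3.0]octan-8-ones. Ring A (O1–C2–C3–C4–C5) closes in the 1,5-mode as a five-membered ring fused to ring B. C3 is controlled by the existing C4 centre, because only the cis-fused bicycle can form, which places the lactone carbonyl (the future CH2OH carbon) cis to the C4 side chain. C2 should form mainly with the aryl group cis to the lactone carbonyl (away from the catalyst ligands); this centre is reset in step 9. The step needs site selectivity for the ether C–H bond over a 1,2-hydride shift from C4–H and over attack on the arenes, and this is secured by the double activation of C2–H (oxygen and electron-rich arene) and the five-membered transition-state geometry.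

**Step 8**
Reactants: 14 (1R,2S,5S,6R)-6-[4-(benzyloxy)-3-methoxyphenyl]-2-(3,4,5-trimethoxyphenyl)-3,7-dioxabicyclo[3.3.0]octan-8-one
Product: 15 (R)-[4-(benzyloxy)-3-methoxyphenyl][(3S,4S,5S)-4-(hydroxymethyl)-5-(3,4,5-trimethoxyphenyl)oxolan-3-yl]methanol
Conditions: LiAlH4, THF, 0 °C; aqueous NaOH work-up
Reagents that add atoms: none
Why: LiAlH4 reduces the lactone to the diol, which opens the temporary ring B and reveals the C3 hydroxymethyl group cis to the C4 side chain; ethers and stereocentres are untouched.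

**Step 9**
Reactants: 15 (R)-[4-(benzyloxy)-3-methoxyphenyl][(3S,4S,5S)-4-(hydroxymethyl)-5-(3,4,5-trimethoxyphenyl)oxolan-3-yl]methanol
Product: 16 (R)-[4-(benzyloxy)-3-methoxyphenyl][(3S,4S,5R)-4-(hydroxymethyl)-5-(3,4,5-trimethoxyphenyl)oxolan-3-yl]methanol
Conditions: n-C12H25SH (0.3 equiv), AIBN (3 × 0.1 equiv), PhCl, 85 °C, Ar
Reagents that add atoms: none
Why: thiol-mediated radical-chain epimerisation (reversible hydrogen-atom abstraction by a thiyl radical at a C–H alpha to an ether oxygen, with return of hydrogen from the thiol) acts on C2–H, the weakest C–H bond at a ring stereocentre, and should equilibrate C2 to the more stable epimer with the aryl group trans to the C3 and C4 substituents; C3–H and C4–H are unactivated, and the carbinol centre, which may also equilibrate, is removed in step 10.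

**Step 10**
Reactants: 16 (R)-[4-(benzyloxy)-3-methoxyphenyl][(3S,4S,5R)-4-(hydroxymethyl)-5-(3,4,5-trimethoxyphenyl)oxolan-3-yl]methanol
Product: 18 4-{[(3S,4S,5R)-4-(hydroxymethyl)-5-(3,4,5-trimethoxyphenyl)oxolan-3-yl]methyl}-2-methoxyphenol, via phenol diol 17 (not isolated)
Conditions: H2 (1 atm), Pd/C (10 wt%), EtOH/AcOH 20:1, rt
Reagents that add atoms: none
Why: catalytic hydrogenolysis cleaves the benzyl ether and then the para-hydroxybenzylic C–OH bond (a known deoxygenation of para-hydroxybenzylic alcohols), whereas the C2–O1 bond has no para-hydroxyl on its aryl group and should be cleaved much more slowly; the three ring stereocentres are untouched.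

**Compound list**

1 | (R)-4-benzyl-1,3-oxazolidin-2-one | O=C1N[C@H](Cc2ccccc2)CO1 | starting material
2 | methyl 4-chloro-4-oxobutanoate | COC(=O)CCC(Cl)=O | starting material
3 | methyl 4-[(4R)-4-benzyl-2-oxo-1,3-oxazolidin-3-yl]-4-oxobutanoate | COC(=O)CCC(=O)N1[C@H](Cc2ccccc2)COC1=O | intermediate
4 | 4-(benzyloxy)-3-methoxybenzaldehyde | O=Cc1ccc(OCc2ccccc2)c(OC)c1 | starting material
5 | methyl (3R,4R)-3-[(4R)-4-benzyl-2-oxo-1,3-oxazolidine-3-carbonyl]-4-[4-(benzyloxy)-3-methoxyphenyl]-4-hydroxybutanoate (syn-aldol adduct) | COC(=O)C[C@@H](C(=O)N1[C@H](Cc2ccccc2)COC1=O)[C@@H](O)c1ccc(OCc2ccccc2)c(OC)c1 | intermediate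
6 | (4R)-4-benzyl-3-{(2R,3R)-2-[4-(benzyloxy)-3-methoxyphenyl]-5-oxooxolane-3-carbonyl}-1,3-oxazolidin-2-one | O=C1C[C@@H](C(=O)N2[C@H](Cc3ccccc3)COC2=O)[C@H](c2ccc(OCc3ccccc3)c(OC)c2)O1 | intermediate
7 | (2R,3R)-2-[4-(benzyloxy)-3-methoxyphenyl]-5-oxooxolane-3-carboperoxoic acid (lithium salt in the flask) | O=C1C[C@@H](C(=O)OO)[C@H](c2ccc(OCc3ccccc3)c(OC)c2)O1 | intermediate
8 | (2R,3R)-2-[4-(benzyloxy)-3-methoxyphenyl]-5-oxooxolane-3-carboxylic acid | O=C1C[C@@H](C(O)=O)[C@H](c2ccc(OCc3ccccc3)c(OC)c2)O1 | intermediate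
9 | (4S,5R)-5-[4-(benzyloxy)-3-methoxyphenyl]-4-(hydroxymethyl)oxolan-2-one | O=C1C[C@@H](CO)[C@H](c2ccc(OCc3ccccc3)c(OC)c2)O1 | intermediate
10 | 5-(bromomethyl)-1,2,3-trimethoxybenzene | COc1cc(CBr)cc(OC)c1OC | starting material
11 | (4S,5R)-5-[4-(benzyloxy)-3-methoxyphenyl]-4-{[(3,4,5-trimethoxyphenyl)methoxy]methyl}oxolan-2-one | O=C1C[C@@H](COCc2cc(OC)c(OC)c(OC)c2)[C@H](c2ccc(OCc3ccccc3)c(OC)c2)O1 | intermediate
12 | (4S,5R)-5-[4-(benzyloxy)-3-methoxyphenyl]-3-(trifluoroacetyl)-4-{[(3,4,5-trimethoxyphenyl)methoxy]methyl}oxolan-2-one (C3 epimers, lithium enolate in the flask) | O=C1C(C(=O)C(F)(F)F)[C@@H](COCc2cc(OC)c(OC)c(OC)c2)[C@H](c2ccc(OCc3ccccc3)c(OC)c2)O1 | intermediate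
13 | (4S,5R)-5-[4-(benzyloxy)-3-methoxyphenyl]-3-diazo-4-{[(3,4,5-trimethoxyphenyl)methoxy]methyl}oxolan-2-one | O=C1C(=[N+]=[N-])[C@@H](COCc2cc(OC)c(OC)c(OC)c2)[C@H](c2ccc(OCc3ccccc3)c(OC)c2)O1 | intermediate
14 | (1R,2S,5S,6R)-6-[4-(benzyloxy)-3-methoxyphenyl]-2-(3,4,5-trimethoxyphenyl)-3,7-dioxabicyclo[3.3.0]octan-8-one (cis-fused; C2 aryl cis to the lactone carbonyl, C6 aryl exo) | O=C1O[C@@H](c2ccc(OCc3ccccc3)c(OC)c2)[C@@H]2CO[C@H](c3cc(OC)c(OC)c(OC)c3)[C@H]12 | intermediate
15 | (R)-[4-(benzyloxy)-3-methoxyphenyl][(3S,4S,5S)-4-(hydroxymethyl)-5-(3,4,5-trimethoxyphenyl)oxolan-3-yl]methanol (all-cis ring) | OC[C@H]1[C@@H](c2cc(OC)c(OC)c(OC)c2)OC[C@H]1[C@@H](O)c1ccc(OCc2ccccc2)c(OC)c1 | intermediate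
16 | (R)-[4-(benzyloxy)-3-methoxyphenyl][(3S,4S,5R)-4-(hydroxymethyl)-5-(3,4,5-trimethoxyphenyl)oxolan-3-yl]methanol | OC[C@H]1[C@H](c2cc(OC)c(OC)c(OC)c2)OC[C@H]1[C@@H](O)c1ccc(OCc2ccccc2)c(OC)c1 | intermediate
17 | 4-{(R)-hydroxy[(3S,4S,5R)-4-(hydroxymethyl)-5-(3,4,5-trimethoxyphenyl)oxolan-3-yl]methyl}-2-methoxyphenol | OC[C@H]1[C@H](c2cc(OC)c(OC)c(OC)c2)OC[C@H]1[C@@H](O)c1ccc(O)c(OC)c1 | intermediate
18 | 4-{[(3S,4S,5R)-4-(hydroxymethyl)-5-(3,4,5-trimethoxyphenyl)oxolan-3-yl]methyl}-2-methoxyphenol | COc1cc(C[C@@H]2CO[C@@H](c3cc(OC)c(OC)c(OC)c3)[C@@H]2CO)ccc1O | target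

**Step count:** 10 steps in total; longest linear sequence 10 steps (1 to 18).

**Steps most likely to fail**

1. Step 9. What may go wrong: slow or incomplete equilibration at C2, or chain inhibition and radical side reactions at the other benzylic positions. Fallback (cationic instead of radical, one stage earlier): the route sets out from 14, which is treated with BF3·OEt2 in CH2Cl2 (−20 °C to rt). The benzylic C2–O bond should ionise reversibly while ring B keeps C3 and C4 locked, and neither arene can reach the cation without forming a bridged ring. Equilibration should favour (1R,2R,5S,6R)-6-[4-(benzyloxy)-3-methoxyphenyl]-2-(3,4,5-trimethoxyphenyl)-3,7-dioxabicyclo[3.3.0]octan-8-one F1, which is reduced with LiAlH4 in THF; the route is rejoined at 16.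

2. Step 7. What may go wrong: diversion of the carbenoid by 1,2-hydride shift from C4–H to a butenolide, by attack on an arene, or by dimerisation. Fallback (ionic closure of the same bond): the route sets out from 9. Acetal exchange with 3,4,5-trimethoxybenzaldehyde dimethyl acetal (PPTS, CH2Cl2) gives the mixed acetal (4S,5R)-5-[4-(benzyloxy)-3-methoxyphenyl]-4-{[methoxy(3,4,5-trimethoxyphenyl)methoxy]methyl}oxolan-2-one F2. LiN(SiMe3)2 and Me3SiCl in THF at −78 °C convert it into the silyl ketene acetal {[(4S,5R)-5-[4-(benzyloxy)-3-methoxyphenyl]-4-{[methoxy(3,4,5-trimethoxyphenyl)methoxy]methyl}-4,5-dihydrofuran-2-yl]oxy}trimethylsilane F3. Me3SiOTf (cat.) in CH2Cl2 at −78 °C ionises the acetal, and the ketene acetal carbon attacks the oxocarbenium ion (intramolecular Mukaiyama-type addition to an acetal), closing C2–C3; the route is rejoined at 14 (either C2 epimer is usable).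

3. Step 10. What may go wrong: over-reduction by hydrogenolytic opening of the tetrahydrofuran at the C2–O1 bond, or stalling at the phenol stage. Fallback (ionic deoxygenation before debenzylation): the route sets out from 16. Et3SiH and CF3CO2H in CH2Cl2 (−40 to 0 °C) remove the benzylic hydroxyl through the 4-benzyloxy-3-methoxybenzylic cation, which should form far more readily than the trimethoxybenzylic one. This gives {(2R,3S,4S)-4-{[4-(benzyloxy)-3-methoxyphenyl]methyl}-2-(3,4,5-trimethoxyphenyl)oxolan-3-yl}methanol F4. Transfer hydrogenolysis (Pd/C, cyclohexa-1,4-diene, EtOH) then removes the benzyl group; the route is rejoined at 18.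

**Further compounds**

F1 | step 9 | (1R,2R,5S,6R)-6-[4-(benzyloxy)-3-methoxyphenyl]-2-(3,4,5-trimethoxyphenyl)-3,7-dioxabicyclo[3.3.0]octan-8-one | O=C1O[C@@H](c2ccc(OCc3ccccc3)c(OC)c2)[C@@H]2CO[C@@H](c3cc(OC)c(OC)c(OC)c3)[C@H]12
F2 | step 7 | (4S,5R)-5-[4-(benzyloxy)-3-methoxyphenyl]-4-{[methoxy(3,4,5-trimethoxyphenyl)methoxy]methyl}oxolan-2-one (acetal carbon as epimer mixture) | O=C1C[C@@H](COC(OC)c2cc(OC)c(OC)c(OC)c2)[C@H](c2ccc(OCc3ccccc3)c(OC)c2)O1
F3 | step 7 | {[(4S,5R)-5-[4-(benzyloxy)-3-methoxyphenyl]-4-{[methoxy(3,4,5-trimethoxyphenyl)methoxy]methyl}-4,5-dihydrofuran-2-yl]oxy}trimethylsilane | C[Si](C)(C)OC1=C[C@@H](COC(OC)c2cc(OC)c(OC)c(OC)c2)[C@H](c2ccc(OCc3ccccc3)c(OC)c2)O1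
F4 | step 10 | {(2R,3S,4S)-4-{[4-(benzyloxy)-3-methoxyphenyl]methyl}-2-(3,4,5-trimethoxyphenyl)oxolan-3-yl}methanol | OC[C@H]1[C@H](c2cc(OC)c(OC)c(OC)c2)OC[C@H]1Cc1ccc(OCc2ccccc2)c(OC)c1
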